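**Plan**
- Retrosynthesis cuts, in order: the two aryl O–CH3 bonds (hydroxyls at depsidone C3 and C6); the dihydropyranone ring (C8–acyl bond and C7 O–C(CH3)2 bond); the lactone O–C(=O) bond; and finally ring A at its formyl carbon–ether carbon bond (C4–C4a) and its methyl carbon–carboxyl carbon bond (C1–C11a).
- Enabling feature: ring A is a pentasubstituted benzene. Its methyl carbon, CH, oxygenated carbon and formyl carbon (C1–C4) correspond to C6, C5, C4 and C3 of 3-formyl-4-methoxy-6-methyl-2-pyrone, and its neighbouring ether and carboxyl carbons (C4a, C11a) are the two sp carbons of a 3-aryloxypropiolate.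
- Forward: ring B is bought as 2,3,4-trimethoxy-6-methylbenzaldehyde and reworked into a mono-benzylated catechol, then its dichlorovinyl ether, then the aryloxy propiolate. Ring A is formed next by pyrone Diels–Alder addition with loss of CO2, followed by the seven-membered lactone, the pyranone ring and demethylation.
- The alkynoate is carried as a benzyl ester, so a single hydrogenolysis unmasks the acid and the phenol together and no hindered benzoate needs saponification.
- Stereochemistry: the target is achiral, with no stereocentre and no stereogenic double bond. The bridgehead centres of the cycloadduct disappear with CO2.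

Key step: step 9

Remark: the four starting materials (1, 4, 11, 20) are assumed to be commercial. Names use the dibenzo[b,e][1,4]dioxepin-11-one numbering: ring A = C1 (CH3), C2 (H), C3 (OH), C4 (CHO), C4a (ether O), C11a (lactone C=O); ring B = C5a (ether O), C6 (OH), C7 (pyranone O), C8 (ketone carbon), C9 (CH3), C9a (lactone O). Pyrone atoms are always called "pyrone C3" and so on.

**Route**

Step 1
Reactants: 1 4-methoxy-6-methyl-2H-pyran-2-one
Product: 3 4-methoxy-6-methyl-2-oxo-2H-pyran-3-carbaldehyde, via α-chloro ether 2 (not isolated)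
Conditions: Cl2CHOCH3, TiCl4, CH2Cl2, 0 °C → rt; then ice/H2O
Reagents that add atoms: dichloromethyl methyl ether COC(Cl)Cl; water O
Why: Rieche formylation is expected at pyrone C3, the nucleophilic carbon β to the 4-methoxy enol ether oxygen (the site at which this pyrone is also halogenated), and the chloro ether 2 collapses to the aldehyde on aqueous work-up.

Step 2
Reactants: 4 2,3,4-trimethoxy-6-methylbenzaldehyde
Product: 5 2-hydroxy-3,4-dimethoxy-6-methylbenzaldehyde
Conditions: BCl3 (1.1 equiv), CH2Cl2, −78 → 0 °C; then H2O
Reagents that add atoms: none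
Why: Chelation-directed Lewis-acid ether cleavage, in which boron held between the formyl oxygen and the ortho methoxy oxygen should release only that methyl group as chloromethane when one equivalent is used cold.

Step 3
Reactants: 5 2-hydroxy-3,4-dimethoxy-6-methylbenzaldehyde
Product: 6 3,4-dimethoxy-2-(methoxymethoxy)-6-methylbenzaldehyde
Conditions: NaH, CH3OCH2Cl, DMF, 0 °C → rt
Reagents that add atoms: chloromethyl methyl ether COCCl
Why: Williamson-type O-alkylation of the sodium phenoxide installs a methoxymethyl ether, which withstands peracid, carbonate and benzylation and can later be taken off with acid while a benzyl ether stays.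

Step 4
Reactants: 6 3,4-dimethoxy-2-(methoxymethoxy)-6-methylbenzaldehyde
Product: 8 3,4-dimethoxy-2-(methoxymethoxy)-6-methylphenol, via aryl formate 7 (not isolated)
Conditions: mCPBA, NaHCO3, CH2Cl2, 0 °C → rt; Na2S2O3 wash; then K2CO3 (cat.), CH3OH, rt
Reagents that add atoms: 3-chloroperoxybenzoic acid OOC(=O)c1cccc(Cl)c1
Why: Dakin-type Baeyer–Villiger oxidation, in which the aryl group bearing ortho and para oxygen donors migrates rather than hydride; formate 7 is then methanolysed by carbonate once the peracid is quenched, and the hydrogencarbonate buffer spares the acetal.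

Step 5
Reactants: 8 3,4-dimethoxy-2-(methoxymethoxy)-6-methylphenol
Product: 9 2-(benzyloxy)-4,5-dimethoxy-3-(methoxymethoxy)-1-methylbenzene
Conditions: BnBr, K2CO3, DMF, rt
Reagents that add atoms: benzyl bromide BrCc1ccccc1
Why: Williamson etherification puts benzyl on the oxygen that will become the lactone oxygen (at C9a); this group should tolerate n-BuLi at −78 °C and the heat of the cycloaddition and is removed by hydrogenolysis.

Step 6
Reactants: 9 2-(benzyloxy)-4,5-dimethoxy-3-(methoxymethoxy)-1-methylbenzene
Product: 10 2-(benzyloxy)-5,6-dimethoxy-3-methylphenol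
Conditions: conc. HCl (cat.), CH3OH, 50 °C
Reagents that add atoms: none
Why: Acid-catalysed transacetalisation to methanol removes the methoxymethyl group and exposes the hydroxyl destined to be the diaryl ether oxygen, while benzyl and methyl aryl ethers are inert to dilute acid.

Step 7
Reactants: 10 2-(benzyloxy)-5,6-dimethoxy-3-methylphenol; 11 trichloroethylene
Product: 12 2-(benzyloxy)-1-{[(E)-1,2-dichloroethenyl]oxy}-5,6-dimethoxy-3-methylbenzene
Conditions: K2CO3, DMF, 70 °C
Reagents that add atoms: none
Why: Dichlorovinyl ether synthesis, in which base turns trichloroethylene into dichloroacetylene and the phenoxide adds to it in anti fashion to give the E ether (a geometry that is erased in the next step).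

Step 8
Reactants: 12 2-(benzyloxy)-1-{[(E)-1,2-dichloroethenyl]oxy}-5,6-dimethoxy-3-methylbenzene
Product: 15 benzyl 3-[2-(benzyloxy)-5,6-dimethoxy-3-methylphenoxy]prop-2-ynoate, via chloroethynyl ether 13 (not isolated), via lithium aryloxyacetylide 14 (not isolated)
Conditions: n-BuLi (2.2 equiv), THF, −78 → −40 °C; then cannulated into ClCO2Bn, THF, −78 °C
Reagents that add atoms: benzyl chloroformate O=C(Cl)OCc1ccccc1
Why: Dehydrochlorination to the chloroalkynyl ether, chlorine–lithium exchange and C-acylation of the resulting acetylide with a chloroformate is the established way from dichlorovinyl ethers to ynol ethers and their propiolate esters, and inverse addition keeps the electrophile in excess.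

Step 9
Reactants: 3 4-methoxy-6-methyl-2-oxo-2H-pyran-3-carbaldehyde; 15 benzyl 3-[2-(benzyloxy)-5,6-dimethoxy-3-methylphenoxy]prop-2-ynoate
Product: 17 benzyl 2-[2-(benzyloxy)-5,6-dimethoxy-3-methylphenoxy]-3-formyl-4-methoxy-6-methylbenzoate, via bridged lactone adduct 16 (not isolated)
Conditions: 3 (1.5 equiv), toluene, 4 Å molecular sieves, sealed tube, 150 °C
Reagents that add atoms: none
Why: The alkyne should add thermally in a [4+2] sense across pyrone C3 and C6 to give the 2-oxabicyclo[2.2.2]octadienone 16, which ejects CO2 by a retro-[4+2] step and, the dienophile being an alkyne, arrives directly at the benzene; the closest known reaction type is the Diels–Alder/decarboxylation sequence of 2-pyrones with alkynoates and heteroatom-substituted alkynes that furnishes benzoates. Ring A is closed as a six-membered carbocycle by the cycloaddition itself, its formyl carbon–ether carbon (C4–C4a) and methyl carbon–carboxyl carbon (C1–C11a) bonds arising in one, probably asynchronous, pericyclic event. The two bridgehead stereocentres of 16 form as a racemate and are erased when CO2 departs, so no stereocontrol is needed. Regioselectivity must place the aryloxy-bearing alkyne carbon on pyrone C3: the ester-bearing alkyne carbon lies β to the donor oxygen and is the nucleophilic end of the push–pull alkyne, matching pyrone C6, the acceptor terminus of a diene depleted by the lactone and formyl carbonyls, whereas pyrone C3, β to the 4-methoxy group, matches the electrophilic oxygen-bearing alkyne carbon, so both polarisations agree. Chemoselectivity for the C3–C6 diene over the formyl enone acting as a heterodiene is expected because the enone terminus (pyrone C4) carries the donating methoxy group and is a weaker acceptor than pyrone C6. An aryl ynol ether lacks the retro-ene route to a ketene that alkyl ynol ethers have and should therefore survive the heating, and the sieves keep out the water that would hydrate it.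

Step 10
Reactants: 17 benzyl 2-[2-(benzyloxy)-5,6-dimethoxy-3-methylphenoxy]-3-formyl-4-methoxy-6-methylbenzoate
Product: 18 3-formyl-2-(2-hydroxy-5,6-dimethoxy-3-methylphenoxy)-4-methoxy-6-methylbenzoic acid
Conditions: H2 (1 atm), 10% Pd/C, EtOAc, rt, stopped after uptake of 2 equiv
Reagents that add atoms: none
Why: Heterogeneous hydrogenolysis removes the benzyl ester and the benzyl aryl ether, while an aryl aldehyde flanked by two ortho oxygens is reduced much more slowly at one atmosphere in ethyl acetate, as is usual for benzyl esters of formyl-bearing depside acids.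

Step 11
Reactants: 18 3-formyl-2-(2-hydroxy-5,6-dimethoxy-3-methylphenoxy)-4-methoxy-6-methylbenzoic acid
Product: 19 3,6,7-trimethoxy-1,9-dimethyl-11-oxo-11H-dibenzo[b,e][1,4]dioxepine-4-carbaldehyde
Conditions: DCC, DMAP (cat.), CH2Cl2 (0.01 M), 0 °C → rt
Reagents that add atoms: none
Why: Steglich-type carbodiimide lactonisation, in which the activated acid is trapped by the neighbouring-ring phenol in a 7-exo-trig closure pre-organised by the diaryl ether, the customary way of closing a depsidone from its hydroxy acid.

Step 12
Reactants: 19 3,6,7-trimethoxy-1,9-dimethyl-11-oxo-11H-dibenzo[b,e][1,4]dioxepine-4-carbaldehyde; 20 3-methylbut-2-enoyl chloride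
Product: 23 di-O-methyl ether of the target (C3-OMe/C6-OMe), via acylated trimethyl ether 21 (not isolated), via C7 phenol enone 22 (not isolated)
Conditions: AlCl3 (4 equiv), CH2Cl2, 0 °C → rt; then ice/H2O
Reagents that add atoms: none
Why: Friedel–Crafts acylation should take C8, the only free carbon of ring B (para to the diaryl ether oxygen, ortho to a methoxy and a methyl group as in the readily acylated 3,4,5-trimethoxytoluene, with ring A switched off by its AlCl3-bound carbonyls); AlCl3 then cleaves the C7 methyl ether chelated to the new ketone, and the aluminium phenoxide closes the pyranone by 6-endo oxa-Michael addition. Acylation, ortho-demethylation and chromanone closure in one pot is known for methoxyarenes with this acid chloride, and any methyl lost from the C3 oxygen here is removed in the final step anyway.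

Step 13
Reactants: 23 di-O-methyl ether of the target (C3-OMe/C6-OMe)
Product: 24 CNP0271978.0 (target)
Conditions: BCl3 (6 equiv), CH2Cl2, −78 °C → rt; then H2O
Reagents that add atoms: none
Why: Lewis-acid ether cleavage, in which BCl3 should remove the C3 methyl through the chelate with the formyl oxygen and the C6 methyl because a methoxy group flanked by two ortho oxygens is twisted out of conjugation and belongs to the hindered ethers that BCl3 cleaves, while the aryl lactone, diaryl ether and chromanone should persist at or below room temperature.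

**Compound list**
1 | 4-methoxy-6-methyl-2H-pyran-2-one | Cc1cc(OC)cc(=O)o1 | starting material
2 | 3-[chloro(methoxy)methyl]-4-methoxy-6-methyl-2H-pyran-2-one (racemic) | Cc1cc(OC)c(C(Cl)OC)c(=O)o1 | intermediate
3 | 4-methoxy-6-methyl-2-oxo-2H-pyran-3-carbaldehyde | Cc1cc(OC)c(C=O)c(=O)o1 | intermediate
4 | 2,3,4-trimethoxy-6-methylbenzaldehyde | COc1cc(C)c(C=O)c(OC)c1OC | starting material
5 | 2-hydroxy-3,4-dimethoxy-6-methylbenzaldehyde | COc1cc(C)c(C=O)c(O)c1OC | intermediate
6 | 3,4-dimethoxy-2-(methoxymethoxy)-6-methylbenzaldehyde | COCOc1c(C=O)c(C)cc(OC)c1OC | intermediate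
7 | 3,4-dimethoxy-2-(methoxymethoxy)-6-methylphenyl formate | COCOc1c(OC=O)c(C)cc(OC)c1OC | intermediate
8 | 3,4-dimethoxy-2-(methoxymethoxy)-6-methylphenol | COCOc1c(O)c(C)cc(OC)c1OC | intermediate
9 | 2-(benzyloxy)-4,5-dimethoxy-3-(methoxymethoxy)-1-methylbenzene | COCOc1c(OCc2ccccc2)c(C)cc(OC)c1OC | intermediate
10 | 2-(benzyloxy)-5,6-dimethoxy-3-methylphenol | Cc1cc(OC)c(OC)c(O)c1OCc1ccccc1 | intermediate
11 | trichloroethylene | ClC=C(Cl)Cl | starting material
12 | 2-(benzyloxy)-1-{[(E)-1,2-dichloroethenyl]oxy}-5,6-dimethoxy-3-methylbenzene | Cc1cc(OC)c(OC)c(O/C(Cl)=C\Cl)c1OCc1ccccc1 | intermediate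
13 | 2-(benzyloxy)-1-[(chloroethynyl)oxy]-5,6-dimethoxy-3-methylbenzene | Cc1cc(OC)c(OC)c(OC#CCl)c1OCc1ccccc1 | intermediate
14 | lithium [2-(benzyloxy)-5,6-dimethoxy-3-methylphenoxy]acetylide | [Li]C#COc1c(OCc2ccccc2)c(C)cc(OC)c1OC | intermediate
15 | benzyl 3-[2-(benzyloxy)-5,6-dimethoxy-3-methylphenoxy]prop-2-ynoate | O=C(OCc1ccccc1)C#COc1c(OCc2ccccc2)c(C)cc(OC)c1OC | intermediate
16 | benzyl 5-[2-(benzyloxy)-5,6-dimethoxy-3-methylphenoxy]-4-formyl-8-methoxy-1-methyl-3-oxo-2-oxabicyclo[2.2.2]octa-5,7-diene-6-carboxylate (racemic) | CC12OC(=O)C(C=O)(C(OC)=C1)C(Oc1c(OCc3ccccc3)c(C)cc(OC)c1OC)=C2C(=O)OCc1ccccc1 | intermediate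
17 | benzyl 2-[2-(benzyloxy)-5,6-dimethoxy-3-methylphenoxy]-3-formyl-4-methoxy-6-methylbenzoate | Cc1cc(OC)c(C=O)c(Oc2c(OCc3ccccc3)c(C)cc(OC)c2OC)c1C(=O)OCc1ccccc1 | intermediate
18 | 3-formyl-2-(2-hydroxy-5,6-dimethoxy-3-methylphenoxy)-4-methoxy-6-methylbenzoic acid | Cc1cc(OC)c(C=O)c(Oc2c(O)c(C)cc(OC)c2OC)c1C(=O)O | intermediate
19 | 3,6,7-trimethoxy-1,9-dimethyl-11-oxo-11H-dibenzo[b,e][1,4]dioxepine-4-carbaldehyde | Cc1cc(OC)c(C=O)c2c1C(=O)Oc1c(C)cc(OC)c(OC)c1O2 | intermediate
20 | 3-methylbut-2-enoyl chloride | CC(C)=CC(=O)Cl | starting material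
21 | 3,6,7-trimethoxy-1,9-dimethyl-8-(3-methylbut-2-enoyl)-11-oxo-11H-dibenzo[b,e][1,4]dioxepine-4-carbaldehyde | Cc1cc(OC)c(C=O)c2c1C(=O)Oc1c(C)c(C(=O)C=C(C)C)c(OC)c(OC)c1O2 | intermediate
22 | 7-hydroxy-3,6-dimethoxy-1,9-dimethyl-8-(3-methylbut-2-enoyl)-11-oxo-11H-dibenzo[b,e][1,4]dioxepine-4-carbaldehyde (present as its aluminium phenoxide) | Cc1cc(OC)c(C=O)c2c1C(=O)Oc1c(C)c(C(=O)C=C(C)C)c(O)c(OC)c1O2 | intermediate
23 | di-O-methyl ether of the target: depsidone 19 carrying a 2,2-dimethyl-2,3-dihydropyran-4-one fused across C7 (ring O) and C8 (ketone carbon), methoxy at C3 and C6 | Cc1cc(OC)c(C=O)c2c1C(=O)Oc1c(C)c3c(c(OC)c1O2)OC(C)(C)CC3=O | intermediate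
24 | CNP0271978.0: 11H-dibenzo[b,e][1,4]dioxepin-11-one with 1-methyl, 3-hydroxy, 4-formyl, 6-hydroxy, 9-methyl and a 2,2-dimethyl-2,3-dihydropyran-4-one fused across C7 (ring O) and C8 (ketone carbon); achiral | Cc1cc(O)c(C=O)c2c1C(=O)Oc1c(C)c3c(c(O)c1O2)OC(C)(C)CC3=O | target

**Count**
Total steps: 13. Longest linear sequence: 12 steps (steps 2–13, from aldehyde 4); the pyrone branch joins after one step.

**Steps most likely to fail**

Step 9. The alkyne may be consumed by addition across the formyl enone acting as a heterodiene, or by hydration or oligomerisation during prolonged heating, before the slower addition across pyrone C3/C6 occurs. The fallback removes the formyl group from the diene and introduces it once ring A exists. Pyrone 1 would be brominated at C3 (NBS, CH3CN, rt) to 3-bromo-4-methoxy-6-methyl-2H-pyran-2-one F1. 3-Bromo-2-pyrones are ambiphilic dienes with no heterodiene unit, and the 4-methoxy group keeps pyrone C3 the donor terminus, so F1 should add to 15 (toluene, sealed tube, 130–150 °C) in the same orientation. The resulting benzyl 5-[2-(benzyloxy)-5,6-dimethoxy-3-methylphenoxy]-4-bromo-8-methoxy-1-methyl-3-oxo-2-oxabicyclo[2.2.2]octa-5,7-diene-6-carboxylate F2 would lose CO2 to give benzyl 2-[2-(benzyloxy)-5,6-dimethoxy-3-methylphenoxy]-3-bromo-4-methoxy-6-methylbenzoate F3. Bromine–magnesium exchange (i-PrMgCl·LiCl, THF, 0 °C → rt; the di-ortho-substituted benzyl ester is shielded), a DMF quench and dilute aqueous HCl work-up would then deliver the aldehyde. This fallback sets out from 1 and 15 and rejoins the route at 17.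

Step 12. Acylation may stall on a ring B deactivated by AlCl3 bound to its neighbouring oxygens, or ether cleavage may proceed unselectively and leave mixtures of partly demethylated, uncyclised ketones. The fallback reverses the order of demethylation and annulation. Depsidone 19 would be demethylated completely (BBr3, CH2Cl2, −78 °C → rt) to 3,6,7-trihydroxy-1,9-dimethyl-11-oxo-11H-dibenzo[b,e][1,4]dioxepine-4-carbaldehyde F4. The free phenol would then be annulated with 3-methylbut-2-enoic acid in P2O5/CH3SO3H at 70 °C, the standard chromanone synthesis from phenols. C-acylation at C8, ortho to the free C7 hydroxyl, should give 3,6,7-trihydroxy-1,9-dimethyl-8-(3-methylbut-2-enoyl)-11-oxo-11H-dibenzo[b,e][1,4]dioxepine-4-carbaldehyde F5 (not isolated), which closes by oxa-Michael addition of the C7 hydroxyl, the only hydroxyl ortho to the ketone. This fallback sets out from 19 and rejoins the route at the target 24.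

Step 8. The lithium acetylide may attack the ynoate as it forms (conjugate addition or double acylation), so that the push–pull alkyne is destroyed in the flask. The fallback draws the ester carbon from CO2 under weakly basic conditions. Acetylide 14 would be generated from 12 as before but quenched with aqueous NH4Cl to give the terminal ynol ether 2-(benzyloxy)-1-(ethynyloxy)-5,6-dimethoxy-3-methylbenzene F6. Carboxylation (CO2 1 atm, Cs2CO3, AgI cat., DMF, 50 °C) should give caesium 3-[2-(benzyloxy)-5,6-dimethoxy-3-methylphenoxy]prop-2-ynoate F7 (not isolated), which is alkylated in the same pot with benzyl bromide. This fallback sets out from 12 and rejoins the route at 15.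

**Further compounds**
F1 | step 9 | 3-bromo-4-methoxy-6-methyl-2H-pyran-2-one | Cc1cc(OC)c(Br)c(=O)o1
F2 | step 9 | benzyl 5-[2-(benzyloxy)-5,6-dimethoxy-3-methylphenoxy]-4-bromo-8-methoxy-1-methyl-3-oxo-2-oxabicyclo[2.2.2]octa-5,7-diene-6-carboxylate (racemic) | CC12OC(=O)C(Br)(C(OC)=C1)C(Oc1c(OCc3ccccc3)c(C)cc(OC)c1OC)=C2C(=O)OCc1ccccc1
F3 | step 9 | benzyl 2-[2-(benzyloxy)-5,6-dimethoxy-3-methylphenoxy]-3-bromo-4-methoxy-6-methylbenzoate | Cc1cc(OC)c(Br)c(Oc2c(OCc3ccccc3)c(C)cc(OC)c2OC)c1C(=O)OCc1ccccc1
F4 | step 12 | 3,6,7-trihydroxy-1,9-dimethyl-11-oxo-11H-dibenzo[b,e][1,4]dioxepine-4-carbaldehyde | Cc1cc(O)c(C=O)c2c1C(=O)Oc1c(C)cc(O)c(O)c1O2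
F5 | step 12 | 3,6,7-trihydroxy-1,9-dimethyl-8-(3-methylbut-2-enoyl)-11-oxo-11H-dibenzo[b,e][1,4]dioxepine-4-carbaldehyde | Cc1cc(O)c(C=O)c2c1C(=O)Oc1c(C)c(C(=O)C=C(C)C)c(O)c(O)c1O2
F6 | step 8 | 2-(benzyloxy)-1-(ethynyloxy)-5,6-dimethoxy-3-methylbenzene | C#COc1c(OCc2ccccc2)c(C)cc(OC)c1OC
F7 | step 8 | caesium 3-[2-(benzyloxy)-5,6-dimethoxy-3-methylphenoxy]prop-2-ynoate | [Cs+].[O-]C(=O)C#COc1c(OCc2ccccc2)c(C)cc(OC)c1OC
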